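The substrate is your small charge, below both nucleophiles, so the reckoning here is a balance of it.

| setting | dusk | winter | summer | midnight |
|---|---|---|---|---|
| substrate | 33 mM (fed, over 2.5 h) | 33 mM | 33 mM | 33 mM |
| first nucleophile | 1.20 equiv | 1.20 equiv (fed, over 2.5 h) | 1.20 equiv | 1.20 equiv (fed, over 40 min) |
| solid second nucleophile | 2.50 equiv | 2.50 equiv | 2.50 equiv | 2.50 equiv |
| time | 12 h | 12 h | 12 h | 12 h |
| remark | the addition at −50 °C, then warmed to −20 °C; the feed brings no volume worth counting | all else is in the flask from the start; the feed brings no volume worth counting | everything together at the start | all else is in the flask from the start; the feed brings no volume worth counting |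
| temperature |  | −20 °C | −20 °C | −20 °C |

    first nucleophile + intermediate → target (k1 = 2.02 /M/s, Ea1 = 44.0 kJ/mol)
    second nucleophile + target → over-reaction product (k2 = 0.00963 /M/s, Ea2 = 60.0 kJ/mol)
    solid second nucleophile ⇌ second nucleophile, rate k3*(cs3 - [second nucleophile]) while solid is left; crystals form when [second nucleophile] > cs3 (cs3 = 2.4 mM, k3 = 0.00480 /s)
    substrate → intermediate (k4 = 2.59 × 10⁻⁴ /s, Ea4 = 83.0 kJ/mol)
    second nucleophile + intermediate → other capture product (k5 = 1.83 /M/s, Ea5 = 47.0 kJ/mol)
    (constants at −20 °C)

- given per volume of solution although it is solid: solid second nucleophile
- at −20 °C the constants are as listed, elsewhere as the activation energies make them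
- at the start none of the solid second nucleophile is in solution

1. the flask with the highest amount of over-reaction product, in percent of the substrate charged ("all alike" if they lie within 1.5 percentage points) (dusk / winter / summer / midnight / all alike)
2. final over-reaction product, as a percentage of the substrate charged, in dusk
3. final over-reaction product, as a percentage of the substrate charged, in winter
4. final over-reaction product, as a percentage of the substrate charged, in summer
5. final over-reaction product, as a percentage of the substrate charged, in midnight

Each substrate ends as target, other capture product or over-reaction product. Each of the last two costs one second nucleophile, so the substrate can claim 40.0% of the solid, and solid stays in the flask.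

That gives you the bench rule: excess solid holds the dissolved second nucleophile near its solubility, 2.4 mM. Dissolving keeps up with over-reaction, since its coefficient 0.00480 /s is larger than the pull of a full charge of target, 3.18 × 10⁻⁴ /s.

At −20 °C the target therefore decays pseudo-first-order, with a lifetime of 12.0 h. In summer, substrate lasts 1.07 h on average, shorter, so take the target's age as the asked time less that. The over-reaction share, the part of everything passing through target that has gone on by the end, is then in summer 59.7%.

Capture comes next. The two nucleophiles take intermediate equally when first nucleophile stands at 2.17 mM. In summer, first nucleophile starts at 39.6 mM, and its charge less one per substrate is 6.60 mM. The logarithm of the ratio of those two, times the crossing level, gives a rough capture of 11.8% of the substrate. My summer is 52.7%. For dusk I assume nothing happens before the warming and take summer's capture, which gives a share of 50.4% and a result of 44.5%.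

The border is the stock of first nucleophile. Hold its feed pace against the opening pace of intermediate. In midnight the ratio is 1.93, twice the pace. In winter it is 0.515, half. Winter's ratio stands under one, so I do not trust my capture figure, which counts on a standing stock, in winter, and I give winter no number. Midnight has a feed too, and I leave it without a number as well.

The forecast names summer, holding that the result “depends mainly on how much target forms and how long it sits”. It stands close to me on summer and dusk, and it also commits to winter and midnight.

| Flask | Forecast | Simulation |
|---|---|---|
| dusk | 44% | 44.5% |
| winter | 43% | 38.4% |
| summer | 52.5% | 53.1% |
| midnight | 51.5% | 50.5% |

The simulation names summer. In summer, over-reaction product stands at 58.2% of target and over-reaction product together, against a share of 59.7%. The neighbour is winter with 2.00 equiv of first nucleophile. Its feed ratio is 0.858, still under one, so take its capture from the run: 20.6%, against 33.2% in winter. The formula for the share has no first nucleophile in it, so I carry the share over at 59.7%, and the reckoning gives 47.4%. The neighbour ends with 45.8% over-reaction product.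

The constants used here are made up; what happens was integrated by code.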